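**Retrosynthetic overview**
- 17 ⇐ 15 (debromolaurinterol): late double electrophilic bromination of the phenol (para, then ortho), as in haloperoxidase tailoring.
- 15 ⇐ 13 ⇐ 10: the cyclopropane closes last, by 1,3-elimination at the tertiary C-1 cation (the laurane C-11 cation); Bu3Sn stands in for the proton that nature removes from the neighbouring one-carbon branch.
- 10 ⇐ 6: the CH2SnBu3 branch is set cis to the aryl group by enolate alkylation followed by kinetic protonation.
- 6 ⇐ 5 ⇐ 4 ⇐ 1 + 2: the cyclopentane closes at the tertiary benzylic (bisabolyl-type) cation, captured by a strained C–C σ bond instead of the π bond used in nature (stereospecific ring expansion of an enantioenriched oxaspirohexane from Shi epoxidation; alkene by Wittig).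
- Ring order: arene bought → cyclopentane (step 3) → cyclopropane (step 5).

Assumption: 1-(2-methoxy-4-methylphenyl)ethan-1-one (1), cyclobutyltriphenylphosphonium bromide (2) and tributyl(iodomethyl)stannane are bought.

**Step 1**
Reactants: 1 1-(2-methoxy-4-methylphenyl)ethan-1-one; 2 cyclobutyltriphenylphosphonium bromide
Product: 4 1-(1-cyclobutylideneethyl)-2-methoxy-4-methylbenzene, via cyclobutylidene(triphenyl)phosphorane 3 (not isolated)
Conditions: 2 (1.6 equiv), KOtBu (1.6 equiv), THF, 0 °C → rt; then 1, reflux, 18 h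
Reagents that add atoms: none
Why: Wittig olefination of the aryl methyl ketone with the non-stabilised cyclobutylidene ylide gives the tetrasubstituted alkylidenecyclobutane; the cyclobutylidene end is symmetric, so no alkene geometry or stereocentre arises.

**Step 2**
Reactants: 4 1-(1-cyclobutylideneethyl)-2-methoxy-4-methylbenzene
Product: 5 (2R)-2-(2-methoxy-4-methylphenyl)-2-methyl-1-oxaspiro[2.3]hexane
Conditions: D-fructose-derived Shi ketone (30 mol%), Oxone (2KHSO5·KHSO4·K2SO4; 1.4 equiv KHSO5), K2CO3, Bu4NHSO4 (5 mol%), MeCN–CH2(OMe)2 / aq. Na2B4O7 buffer (pH 10.5), −10 → 0 °C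
Reagents that add atoms: potassium peroxymonosulfate (active part of Oxone), [K+].[O-]S(=O)(=O)OO
Why: Shi epoxidation (chiral dioxirane, spiro transition state) should differentiate the alkene faces as it does for 1-arylcycloalkenes, giving the benzylic oxirane carbon as R; this is the only stereocentre the route takes from a catalyst.

**Step 3**
Reactants: 5 (2R)-2-(2-methoxy-4-methylphenyl)-2-methyl-1-oxaspiro[2.3]hexane
Product: 6 (2S)-2-(2-methoxy-4-methylphenyl)-2-methylcyclopentan-1-one
Conditions: Et2AlCl (1.0 equiv), toluene, −78 °C, 30 min; aqueous quench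
Reagents that add atoms: none
Why: Semipinacol-type (Meinwald) ring expansion: Al-assisted opening of the benzylic C–O bond develops the tertiary benzylic cation and a strained cyclobutane C–C bond migrates anti to the departing oxygen, so the five-membered ring closes with inversion and the quaternary centre emerges as S.

**Step 4**
Reactants: 6 (2S)-2-(2-methoxy-4-methylphenyl)-2-methylcyclopentan-1-one
Product: 10 (2S,5S)-2-(2-methoxy-4-methylphenyl)-2-methyl-5-[(tributylstannyl)methyl]cyclopentan-1-one, via kinetic lithium enolate 7 (not isolated), via alkylated ketone epimers 8 (not isolated), via stannylmethyl lithium enolate 9 (not isolated)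
Conditions: LiN(iPr)2 (1.05 equiv), THF, −78 °C; Bu3SnCH2I (1.0 equiv), DMPU, −78 → −20 °C; LiN(iPr)2 (1.3 equiv), −78 → 0 °C; 2,6-di-tert-butyl-4-methylphenol (3 equiv), −78 °C; H2O
Reagents that add atoms: tributyl(iodomethyl)stannane, CCCC[Sn](CCCC)(CCCC)CI
Why: SN2 enolate alkylation, then re-enolisation and kinetic protonation: reagents approach C-5 anti to the larger aryl group on C-2, so the bulky phenol delivers H trans to aryl and leaves CH2SnBu3 cis to it (5S), the opposite of what alkylation alone gives.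

**Step 5**
Reactants: 10 (2S,5S)-2-(2-methoxy-4-methylphenyl)-2-methyl-5-[(tributylstannyl)methyl]cyclopentan-1-one
Product: 13 (1S,2R,5R)-2-(2-methoxy-4-methylphenyl)-1,2-dimethylbicyclo[3.1.0]hexane, via lithium alkoxide 11 (not isolated), via tertiary chlorosulfite 12 (not isolated)
Conditions: MeLi (1.15 equiv), Et2O, −78 °C, 1 h; SOCl2 (1.3 equiv), CH2Cl2, −78 → 0 °C; aq. NaHCO3
Reagents that add atoms: methyllithium, [Li]C
Why: 1,2-addition of MeLi, then the chlorosulfite ionises to the tertiary C-1 cation, which is quenched by γ-stannyl 1,3-elimination (the C–Sn σ bond attacks with inversion at CH2, Bu3SnCl leaves); the cyclopropane therefore closes on the face that carries the CH2SnBu3 branch, cis to aryl, fixing C-1 (S) and C-5 (R), while the carbinol configuration is erased in the cation and no acid is generated.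

**Step 6**
Reactants: 13 (1S,2R,5R)-2-(2-methoxy-4-methylphenyl)-1,2-dimethylbicyclo[3.1.0]hexane
Product: 15 2-[(1S,2R,5R)-1,2-dimethylbicyclo[3.1.0]hexan-2-yl]-5-methylphenol (debromolaurinterol), via sodium phenoxide 14 (not isolated)
Conditions: NaSEt (5 equiv), DMF, 130 °C, 6 h; aq. NH4Cl
Reagents that add atoms: none
Why: SN2 O-demethylation of the hindered aryl methyl ether by thiolate in a dipolar aprotic solvent; the basic medium leaves the acid-labile cyclopropane and all three stereocentres untouched.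

**Step 7**
Reactants: 15 2-[(1S,2R,5R)-1,2-dimethylbicyclo[3.1.0]hexan-2-yl]-5-methylphenol
Product: 17 2,4-dibromo-6-[(1S,2R,5R)-1,2-dimethylbicyclo[3.1.0]hexan-2-yl]-3-methylphenol, via laurinterol 16 (not isolated)
Conditions: NBS (2.05 equiv), NaHCO3 (3 equiv), MeCN, −10 → 20 °C, dark
Reagents that add atoms: N-bromosuccinimide, O=C1CCC(=O)N1Br
Why: Electrophilic aromatic bromination of the phenol, first para and then at the remaining ortho position between OH and CH3 (the other ortho site carries the bicycle, as in the dibromination of thymol); the buffer keeps HBr from opening the cyclopropane.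

**Compound list**
1 | 1-(2-methoxy-4-methylphenyl)ethan-1-one | COc1cc(C)ccc1C(C)=O | starting material
2 | cyclobutyltriphenylphosphonium bromide | [Br-].C1CC(C1)[P+](c1ccccc1)(c1ccccc1)c1ccccc1 | starting material
3 | cyclobutylidene(triphenyl)phosphorane | C1CC(C1)=P(c1ccccc1)(c1ccccc1)c1ccccc1 | intermediate
4 | 1-(1-cyclobutylideneethyl)-2-methoxy-4-methylbenzene | COc1cc(C)ccc1C(C)=C1CCC1 | intermediate
5 | (2R)-2-(2-methoxy-4-methylphenyl)-2-methyl-1-oxaspiro[2.3]hexane | COc1cc(C)ccc1[C@@]1(C)OC12CCC2 | intermediate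
6 | (2S)-2-(2-methoxy-4-methylphenyl)-2-methylcyclopentan-1-one | COc1cc(C)ccc1[C@]1(C)CCCC1=O | intermediate
7 | lithium (5S)-5-(2-methoxy-4-methylphenyl)-5-methylcyclopent-1-en-1-olate | COc1cc(C)ccc1[C@]1(C)CCC=C1O[Li] | intermediate
8 | (2S)-2-(2-methoxy-4-methylphenyl)-2-methyl-5-[(tributylstannyl)methyl]cyclopentan-1-one, mixture of C-5 epimers | COc1cc(C)ccc1[C@]1(C)CCC(C[Sn](CCCC)(CCCC)CCCC)C1=O | intermediate
9 | lithium (5S)-5-(2-methoxy-4-methylphenyl)-5-methyl-2-[(tributylstannyl)methyl]cyclopent-1-en-1-olate | COc1cc(C)ccc1[C@]1(C)CCC(C[Sn](CCCC)(CCCC)CCCC)=C1O[Li] | intermediate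
10 | (2S,5S)-2-(2-methoxy-4-methylphenyl)-2-methyl-5-[(tributylstannyl)methyl]cyclopentan-1-one | COc1cc(C)ccc1[C@]1(C)CC[C@H](C[Sn](CCCC)(CCCC)CCCC)C1=O | intermediate
11 | lithium (1S,2S,5S)-2-(2-methoxy-4-methylphenyl)-1,2-dimethyl-5-[(tributylstannyl)methyl]cyclopentan-1-olate | COc1cc(C)ccc1[C@]1(C)CC[C@H](C[Sn](CCCC)(CCCC)CCCC)[C@]1(C)O[Li] | intermediate
12 | (1S,2S,5S)-2-(2-methoxy-4-methylphenyl)-1,2-dimethyl-5-[(tributylstannyl)methyl]cyclopentyl chlorosulfite | COc1cc(C)ccc1[C@]1(C)CC[C@H](C[Sn](CCCC)(CCCC)CCCC)[C@]1(C)OS(Cl)=O | intermediate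
13 | (1S,2R,5R)-2-(2-methoxy-4-methylphenyl)-1,2-dimethylbicyclo[3.1.0]hexane | COc1cc(C)ccc1[C@]1(C)CC[C@@H]2C[C@@]21C | intermediate
14 | sodium 2-[(1S,2R,5R)-1,2-dimethylbicyclo[3.1.0]hexan-2-yl]-5-methylphenolate | Cc1ccc([C@]2(C)CC[C@@H]3C[C@@]32C)c([O-])c1.[Na+] | intermediate
15 | 2-[(1S,2R,5R)-1,2-dimethylbicyclo[3.1.0]hexan-2-yl]-5-methylphenol (debromolaurinterol) | Cc1ccc([C@]2(C)CC[C@@H]3C[C@@]32C)c(O)c1 | intermediate
16 | 4-bromo-2-[(1S,2R,5R)-1,2-dimethylbicyclo[3.1.0]hexan-2-yl]-5-methylphenol (laurinterol) | Cc1cc(O)c([C@]2(C)CC[C@@H]3C[C@@]32C)cc1Br | intermediate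
17 | 2,4-dibromo-6-[(1S,2R,5R)-1,2-dimethylbicyclo[3.1.0]hexan-2-yl]-3-methylphenol | Cc1c(Br)cc([C@]2(C)CC[C@@H]3C[C@@]32C)c(O)c1Br | target

**Totals**
Total steps: 7. Longest linear sequence: 7.

**Steps most likely to fail**

Step 2. The alkene is tetrasubstituted and ortho-substituted, so the enantiomeric excess may be modest, and the electron-rich epoxide 5 is labile and must be used crude. The R assignment rests on analogy; if the antipode of 5 forms, a retentive LiI rearrangement still leads to 6. Fallback, setting out from 4 and coming back at 6 (it also bypasses step 3): mCPBA/NaHCO3 gives the racemic epoxide F1, which Et2AlCl rearranges to the racemic ketone F2. Reduction with BH3·SMe2 and 10 mol% (S)-2-methyl-CBS-oxazaborolidine delivers hydride to the same carbonyl face of both enantiomers, giving the separable diastereomers (1R,2S)-alcohol F3 and (1R,2R)-alcohol F4. Chromatography and oxidation of F3 (Pr4N[RuO4] cat., N-methylmorpholine N-oxide) return 6.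

Step 4. The C-5 configuration depends on a 1,3-facial bias from the aryl/methyl pair on C-2, which may be small. If the bias is real but reversed, omitting the re-enolisation gives 10 directly. Fallback, setting out from 6 and coming back at 11, which replaces 1,3-induction by a ring-fusion constraint: direct α-methylenation ((CH2O)n, N-methylanilinium trifluoroacetate, THF, reflux) gives the α-methylene ketone F5. MeLi/CeCl3 adds anti to the aryl group to give the tertiary allylic alcohol F6, and ClSiMe2H/Et3N gives the hydrodimethylsilyl ether F7. H2PtCl6-catalysed intramolecular hydrosilylation closes the cis-fused oxasilolane F8, whose ring fusion forces the new CH2 onto the face of the C-1 oxygen and hence of the aryl group. Tamao oxidation (H2O2, KF, KHCO3) gives the diol F9, TsCl/pyridine the primary tosylate F10, and Bu3SnLi the γ-stannyl alcohol F11. n-BuLi at −78 °C converts F11 into the lithium alkoxide 11, which is treated with SOCl2 as in step 5.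

Step 5. Methyl addition to the hindered, enolisable ketone may be incomplete. The chlorosulfite may collapse to the tertiary chloride or eliminate. The cation may also be diverted by the ortho-methoxyaryl group (aryl shift, or O-capture to an aplysin-type ether) before tin-assisted closure. Fallback, setting out from 10 and coming back at 13, which enters the same cation by olefin protonation with no chloride or base present: Wittig methylenation (Ph3P=CH2, toluene, 80 °C) gives the exocyclic alkene F12, and TfOH (1.0 equiv, CH2Cl2, −78 °C, then Et3N) protonates the 1,1-disubstituted alkene to the C-1 cation, which closes to 13 with loss of Bu3SnOTf.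

**Further compounds**
F1 | step 2 | rac-2-(2-methoxy-4-methylphenyl)-2-methyl-1-oxaspiro[2.3]hexane | COc1cc(C)ccc1C1(C)OC12CCC2
F2 | step 2 | rac-2-(2-methoxy-4-methylphenyl)-2-methylcyclopentan-1-one | COc1cc(C)ccc1C1(C)CCCC1=O
F3 | step 2 | (1R,2S)-2-(2-methoxy-4-methylphenyl)-2-methylcyclopentan-1-ol | COc1cc(C)ccc1[C@]1(C)CCC[C@H]1O
F4 | step 2 | (1R,2R)-2-(2-methoxy-4-methylphenyl)-2-methylcyclopentan-1-ol | COc1cc(C)ccc1[C@@]1(C)CCC[C@H]1O
F5 | step 4 | (2S)-2-(2-methoxy-4-methylphenyl)-2-methyl-5-methylidenecyclopentan-1-one | COc1cc(C)ccc1[C@]1(C)CCC(=C)C1=O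
F6 | step 4 | (1S,2S)-2-(2-methoxy-4-methylphenyl)-1,2-dimethyl-5-methylidenecyclopentan-1-ol | COc1cc(C)ccc1[C@]1(C)CCC(=C)[C@]1(C)O
F7 | step 4 | {[(1S,2S)-2-(2-methoxy-4-methylphenyl)-1,2-dimethyl-5-methylidenecyclopentyl]oxy}dimethylsilane | COc1cc(C)ccc1[C@]1(C)CCC(=C)[C@]1(C)O[SiH](C)C
F8 | step 4 | (3aS,6S,6aS)-6-(2-methoxy-4-methylphenyl)-2,2,6,6a-tetramethylhexahydro-2H-cyclopenta[d][1,2]oxasilole | COc1cc(C)ccc1[C@]1(C)CC[C@@H]2C[Si](C)(C)O[C@@]21C
F9 | step 4 | (1S,2S,5R)-5-(hydroxymethyl)-2-(2-methoxy-4-methylphenyl)-1,2-dimethylcyclopentan-1-ol | COc1cc(C)ccc1[C@]1(C)CC[C@H](CO)[C@]1(C)O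
F10 | step 4 | [(1R,2S,3S)-2-hydroxy-3-(2-methoxy-4-methylphenyl)-2,3-dimethylcyclopentyl]methyl 4-methylbenzenesulfonate | COc1cc(C)ccc1[C@]1(C)CC[C@H](COS(=O)(=O)c2ccc(C)cc2)[C@]1(C)O
F11 | step 4 | (1S,2S,5S)-2-(2-methoxy-4-methylphenyl)-1,2-dimethyl-5-[(tributylstannyl)methyl]cyclopentan-1-ol | COc1cc(C)ccc1[C@]1(C)CC[C@H](C[Sn](CCCC)(CCCC)CCCC)[C@]1(C)O
F12 | step 5 | tributyl{[(1S,3R)-3-(2-methoxy-4-methylphenyl)-3-methyl-2-methylidenecyclopentyl]methyl}stannane | COc1cc(C)ccc1[C@]1(C)CC[C@H](C[Sn](CCCC)(CCCC)CCCC)C1=C
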